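The rate constants are made up; the flask was simulated.

By the scheme, each substrate molecule that reacts spends one reagent molecule and becomes target, so the sum of substrate, target and isomer of the product stays at the substrate charge.

| setting | larch | birch | ash | oak |
|---|---|---|---|---|
| substrate | 0.079 M | 0.079 M | 0.079 M | 0.079 M |
| reagent | 0.118 M | 0.118 M | 0.118 M | 0.118 M |
| catalyst | 42 µM | 42 µM | 42 µM | 42 µM |
| temperature | 35 °C | 65 °C | 50 °C | 80 °C |
| time | 12 min | 12 min | 12 min | 12 min |

    substrate + reagent + catalyst → target + catalyst, rate k1*[substrate]*[reagent]*[catalyst]/(1 + ([substrate]/sat1)) (sat1 = 0.212 M, k1 = 62700 L² mol⁻² min⁻¹, Ea1 = 36.0 kJ mol⁻¹)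
    target ⇌ isomer of the product (K2 = 4.6, k2 = 0.0302 min⁻¹, Ea2 = 85.0 kJ mol⁻¹, ΔH2 = 15.0 kJ mol⁻¹)
    (constants at 35 °C)

- constants are those at 35 °C; use the activation energies and enthalpies for any other temperature

- the flask that comes out highest in amount of target, in percent of the substrate charged, or "all alike" when all lie within 1.5 percentage points (larch / birch / ash / oak / all alike)
- target at the end, in percent of the substrate charged, larch
- target at the end, in percent of the substrate charged, birch
- target at the end, in percent of the substrate charged, ash
- target at the end, in percent of the substrate charged, oak

**Bench rule.** As a rule of thumb, I count a reversible step as finished after 3 half-lives, and target then stands at its equilibrium share: one over one plus the equilibrium constant. In oak the equilibrium constant is 9.70 and the relaxation half-life of the second step is 0.304 min, so 12 min is longer than 3 of them. A substrate molecule in oak lasts about 1.11 min, which is also shorter than 12 min, so I reckon target there at 9.35%.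

**The border.** In larch the relaxation half-life is 18.9 min, so the time holds 0.635 half-lives, fewer than the rule asks. The rule stops working there, and I follow one molecule instead.

**The fork.** In larch a substrate molecule turns into target at c(reagent) times c(catalyst) times the first rate constant, divided by one plus c(substrate) over the saturation constant. I take c(reagent) midway through its course, which is its charge less half the substrate charge, keep c(substrate) in the divisor at its charge, and get 0.151 min⁻¹. A target molecule leaves at 0.0302 min⁻¹, and the way back is slower than the way out, so I drop it. The first rate over the second is 4.99 in larch. This is the fork ratio, a selectivity factor. Two first-order steps in a row then give larch 66.5% target.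

**On heating.** The second step has the higher activation energy, and from larch to oak it speeds up by 69 against 6.0 for the first step. The fork ratio therefore falls to 0.434 in oak, and I pick the coolest flask: larch.

**The forecast.** It puts larch on top, with 67.5% there, 33.6% in ash, 12.1% in birch and 9.4% in oak, since “heating mainly drains target into the isomer”.

**The result.** The simulation puts larch on top, with 67.2% there, 33.3% in ash, 12.1% in birch and 9.35% in oak. With 1.7 × 10⁻⁴ M of catalyst in the larch recipe and all else held, the fork ratio becomes 20.2, and the same two-step reckoning gives 73.2% target. That neighbour flask reads 73.6% target, with 26.2% isomer of the product and 0.28% substrate left.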